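**Retrosynthetic overview**

1. The target is a cycloheptane (ring A) cis-fused to an α-methylene-γ-butyrolactone (ring B); the last disconnection removes two silyl ethers (C5–O and the side-chain carbinol).
2. Key disconnection: the lactone bond O1–C8a and the ester bond O–C8 are made in one three-component operation (acid 25, iodine, silver (2S)-2-methylbutanoate 27), an interrupted Prévost reaction. The enabling feature is the C8=C8a alkene of ring A, which lies between C3a (carrying the acrylic acid) and the tertiary carbinol C7 (hydroxyl anti to the incoming iodine).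
3. Acid 25 comes from cycloheptenone 14 by 1,2-addition of the chiral-pool dithiane 19 (sets C7), dithiane hydrolysis and oxidation of the C3 arm.
4. Ring A is closed by ring-closing metathesis at C8=C8a of vinyl ketone 13; C5/C6 come from an Evans syn-aldol, C3a from a Johnson–Claisen rearrangement with chirality transfer from (2R)-but-3-yn-2-ol.
5. Ring order: ring A (step 10), then ring B (step 18).

Key step: step 18

Remark: target locants follow 2H-cyclohepta[b]furan (O1, C2, C3, C3a, C4–C8, C8a); TBS = tert-butyldimethylsilyl, TBSO = its ether.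

**Route**

Step 1
Reactants: 1 2-bromoprop-2-en-1-ol
Product: 2 [(2-bromoprop-2-en-1-yl)oxy](tert-butyl)dimethylsilane
Conditions: TBSCl, imidazole, DMF, 0 → 23 °C
Reagents that add atoms: tert-butyldimethylsilyl chloride, CC(C)(C)[Si](C)(C)Cl
Why: Routine silylation of a primary allylic alcohol with a silyl chloride and imidazole; no stereocentre is involved.

Step 2
Reactants: 2 [(2-bromoprop-2-en-1-yl)oxy](tert-butyl)dimethylsilane; 3 (2R)-but-3-yn-2-ol
Product: 4 (2R)-5-(TBSO-methyl)hex-5-en-3-yn-2-ol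
Conditions: Pd(PPh3)2Cl2 (3 mol %), CuI (6 mol %), Et3N, THF, 23 → 40 °C
Reagents that add atoms: none
Why: Sonogashira coupling of a vinyl bromide with a terminal alkyne tolerates the free secondary alcohol and does not touch its stereocentre.

Step 3
Reactants: 4 (2R)-5-(TBSO-methyl)hex-5-en-3-yn-2-ol
Product: 5 (2R,3E)-5-(TBSO-methyl)hexa-3,5-dien-2-ol
Conditions: NaAlH2(OCH2CH2OMe)2, THF, 0 → 23 °C; aq. potassium sodium tartrate
Reagents that add atoms: none
Why: Alkoxide-directed trans-hydroalumination of a propargylic alcohol should give only the E allylic alcohol, the carbinol centre being a spectator.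

Step 4
Reactants: 5 (2R,3E)-5-(TBSO-methyl)hexa-3,5-dien-2-ol
Product: 6 ethyl (3R,4E)-3-(3-TBSO-prop-1-en-2-yl)hex-4-enoate
Conditions: CH3C(OEt)3 (6 equiv), EtCO2H (0.1 equiv), xylenes, 135 °C, EtOH distilled off
Reagents that add atoms: triethyl orthoacetate, CCOC(C)(OCC)OCC
Why: Johnson–Claisen rearrangement through a chair transition state with the carbinol methyl equatorial transfers the C2 chirality suprafacially to the new C3 centre (R, the future C3a) and fixes the E-propenyl group.

Step 5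
Reactants: 6 ethyl (3R,4E)-3-(3-TBSO-prop-1-en-2-yl)hex-4-enoate
Product: 7 (3R,4E)-3-(3-TBSO-prop-1-en-2-yl)hex-4-enal
Conditions: i-Bu2AlH (1.1 equiv), CH2Cl2, −78 °C; MeOH, aq. potassium sodium tartrate
Reagents that add atoms: none
Why: Low-temperature DIBAL-H reduction of an ester stops at the aluminium hemiacetal, which gives the aldehyde on work-up; the β-stereocentre cannot epimerize.

Step 6
Reactants: 7 (3R,4E)-3-(3-TBSO-prop-1-en-2-yl)hex-4-enal; 8 (4S)-4-benzyl-3-propanoyl-1,3-oxazolidin-2-one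
Product: 10 (4S)-4-benzyl-3-[(2S,3R,5R,6E)-5-(3-TBSO-prop-1-en-2-yl)-3-hydroxy-2-methyloct-6-enoyl]-1,3-oxazolidin-2-one, via boron enolate 9 (not isolated)
Conditions: 8, Bu2BOTf, i-Pr2NEt, CH2Cl2, −78 → 0 °C; then 7, −78 → 0 °C; pH 7 buffer, MeOH, 30% H2O2
Reagents that add atoms: none
Why: Evans syn-aldol reaction: the Z-boron enolate reacts through a Zimmerman–Traxler chair on the face away from the benzyl group, setting C2 (S, future C6) and C3 (R, future C5) under reagent control whatever the remote C5 centre.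

Step 7
Reactants: 10 Evans aldol adduct
Product: 11 (2S,3R,5R,6E)-5-(3-TBSO-prop-1-en-2-yl)-3-hydroxy-N-methoxy-N,2-dimethyloct-6-enamide
Conditions: MeNHOMe·HCl, AlMe3, CH2Cl2, −20 → 0 °C
Reagents that add atoms: N,O-dimethylhydroxylamine hydrochloride, CNOC.Cl
Why: Aluminium amide transamination to the Weinreb amide is assisted by the free β-hydroxyl, cleaves only the exocyclic imide carbonyl and does not epimerize the α-centre.

Step 8
Reactants: 11 hydroxy Weinreb amide
Product: 12 (2S,3R,5R,6E)-3-TBSO-5-(3-TBSO-prop-1-en-2-yl)-N-methoxy-N,2-dimethyloct-6-enamide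
Conditions: TBSOTf, 2,6-lutidine, CH2Cl2, −78 → 0 °C
Reagents that add atoms: tert-butyldimethylsilyl trifluoromethanesulfonate, CC(C)(C)[Si](C)(C)OS(=O)(=O)C(F)(F)F
Why: Silylation of the secondary alcohol blocks retro-aldol and oxa-Michael pathways in the vinyl ketone that follows.

Step 9
Reactants: 12 silylated Weinreb amide
Product: 13 (4S,5R,7R,8E)-5-TBSO-7-(3-TBSO-prop-1-en-2-yl)-4-methyldeca-1,8-dien-3-one
Conditions: CH2=CHMgBr (3 equiv), THF, 0 °C; inverse quench into cold 1 M HCl
Reagents that add atoms: vinylmagnesium bromide, C=C[Mg]Br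
Why: Grignard addition to a Weinreb amide stops at the magnesium chelate, and the acidic inverse quench releases the vinyl ketone while keeping the liberated amine from adding to it.

Step 10
Reactants: 13 vinyl ketone
Product: 14 (4R,6R,7S)-6-TBSO-4-(3-TBSO-prop-1-en-2-yl)-7-methylcyclohept-2-en-1-one
Conditions: RuCl2(=CHPh)(PCy3)(H2IMes) (second-generation Grubbs catalyst, 5 mol %), CH2Cl2 (0.003 M), 40 °C
Reagents that add atoms: none
Why: Ring-closing metathesis between the E-propenyl group (initiation site) and the enone vinyl group closes ring A at the future C8=C8a bond with loss of propene, the hindered 1,1-disubstituted alkene not competing; no stereocentre changes.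

Step 11
Reactants: 15 1,3-dithiane; 16 (2R)-2-methyloxirane
Product: 18 (2R)-1-(1,3-dithian-2-yl)propan-2-ol, via 2-lithio-1,3-dithiane 17 (not isolated)
Conditions: n-BuLi, THF, −30 °C; then 16, −30 → 0 °C; H2O
Reagents that add atoms: none
Why: Corey–Seebach alkylation, the dithiane anion opening the epoxide by SN2 attack at the unsubstituted carbon so that the R carbinol centre is retained.

Step 12
Reactants: 18 (2R)-1-(1,3-dithian-2-yl)propan-2-ol
Product: 19 tert-butyl{[(2R)-1-(1,3-dithian-2-yl)propan-2-yl]oxy}dimethylsilane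
Conditions: TBSCl, imidazole, DMF, 23 °C
Reagents that add atoms: tert-butyldimethylsilyl chloride, CC(C)(C)[Si](C)(C)Cl
Why: Routine silylation that removes the acidic proton before the second dithiane metalation.

Step 13
Reactants: 19 silylated dithiane; 14 cycloheptenone
Product: 21 (1R,4R,6R,7S)-6-TBSO-4-(3-TBSO-prop-1-en-2-yl)-1-{2-[(2R)-2-TBSO-propyl]-1,3-dithian-2-yl}-7-methylcyclohept-2-en-1-ol, via lithiated dithiane 20 (not isolated)
Conditions: 19 (1.8 equiv), n-BuLi, THF, −20 °C, 2 h; then 14, −78 °C; aq. NH4Cl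
Reagents that add atoms: none
Why: 1,2-addition of a 2-lithio-2-alkyl-1,3-dithiane (Corey–Seebach acyl anion) to an enone in THF without HMPA, the bulky nucleophile entering anti to the adjacent C7 methyl group, which should set the tertiary carbinol (C1, R; future C7) with its hydroxyl cis to that methyl.

Step 14
Reactants: 21 dithiane carbinol
Product: 22 (3R)-3-TBSO-1-[(1R,4R,6R,7S)-6-TBSO-4-(3-TBSO-prop-1-en-2-yl)-1-hydroxy-7-methylcyclohept-2-en-1-yl]butan-1-one
Conditions: PhI(O2CCF3)2 (1.5 equiv), NaHCO3, MeCN/H2O 9:1, 0 °C, 10 min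
Reagents that add atoms: water, O
Why: Oxidative dithiane hydrolysis with bis(trifluoroacetoxy)iodobenzene is fast at 0 °C and, under bicarbonate buffering, spares alkenes, silyl ethers and the tertiary alcohol.

Step 15
Reactants: 22 tris-silyl ketol
Product: 23 (3R)-3-TBSO-1-[(1R,4R,6R,7S)-6-TBSO-1-hydroxy-4-(3-hydroxyprop-1-en-2-yl)-7-methylcyclohept-2-en-1-yl]butan-1-one
Conditions: HF·pyridine, pyridine, THF, 0 °C
Reagents that add atoms: none
Why: Buffered HF·pyridine should cleave the unhindered primary allylic silyl ether much faster than the two secondary ones.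

Step 16
Reactants: 23 primary allylic alcohol
Product: 25 2-[(1R,4R,5S,6R)-6-TBSO-4-hydroxy-5-methyl-4-[(3R)-3-TBSO-butanoyl]cyclohept-2-en-1-yl]prop-2-enoic acid, via enal 24 (not isolated)
Conditions: TEMPO (10 mol %), PhI(OAc)2, CH2Cl2, 23 °C; then t-BuOH/H2O, 2-methylbut-2-ene, NaH2PO4, NaClO2, 0 → 23 °C
Reagents that add atoms: sodium chlorite, [Na+].[O-]Cl=O
Why: Oxoammonium oxidation of the primary allylic alcohol to the 2-substituted acrolein followed in the same flask by Pinnick oxidation gives the acrylic acid without touching the tertiary ketol or the alkenes.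

Step 17
Reactants: 26 (2S)-2-methylbutanoic acid
Product: 27 silver (2S)-2-methylbutanoate, AgO2CCH(CH3)CH2CH3
Conditions: NaOH (1.0 equiv), H2O; then AgNO3 (1.0 equiv), H2O, dark, 23 °C; filter, dry in vacuo
Reagents that add atoms: silver nitrate, [Ag+].[O-][N+](=O)[O-]
Why: Salt metathesis precipitates the silver carboxylate under near-neutral aqueous conditions that do not epimerize the α-centre.

Step 18
Reactants: 25 cycloheptenyl acrylic acid; 27 silver (2S)-2-methylbutanoate
Product: 30 (3aS,5R,6S,7S,8S,8aR)-5-TBSO-7-hydroxy-6-methyl-3-methylidene-2-oxo-7-[(3R)-3-TBSO-butanoyl]octahydro-2H-cyclohepta[b]furan-8-yl (2S)-2-methylbutanoate, via iodolactone 28 (not isolated), via epoxide 29 (not isolated)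
Conditions: 27 (2.5 equiv), I2 (1.05 equiv), 4 Å molecular sieves, dry PhMe, dark, 0 → 23 °C, 2 h; then 70 °C
Reagents that add atoms: none
Why: Proposed new method: an interrupted Prévost reaction in which the substrate's own carboxylic acid plays the first carboxylate and a hydroxyl relays the second one; the closest known reaction types are the Prévost trans-diacyloxylation of alkenes (I2, silver carboxylate), iodolactonization, and silver-assisted closure of trans-iodohydrins to oxiranes followed by carboxylic acid opening of α,β-epoxy ketones at the β-carbon. The acyl hypoiodite formed from 27 and I2 iodinates the C8=C8a alkene reversibly, and only the iodonium ion on the face opposite the C3a arm is captured, by 5-exo-trig attack of the carboxylate oxygen at C8a, which forms the O1–C8a bond and cis-fused ring B (C8a R, fixed by the tether from C3a) and leaves iodine on C8 in 28. Silver ion then abstracts iodide while the anti-periplanar C7 hydroxyl closes oxirane 29 (3-exo-tet, inversion at C8), and the 2-methylbutanoic acid released opens 29 at C8 with a second inversion, so the ester oxygen ends on the face where iodine stood, trans to O1 and to the C7 hydroxyl (C8 S, controlled by the C7 centre through double inversion). The step needs 5-exo over 6-endo lactonization (kinetically favoured γ-lactone), iodination of the ring alkene rather than the electron-poor acrylic alkene, and opening of 29 at the secondary C8 rather than at the quaternary C7, which the adjacent ketone deactivates toward ionization. Keeping the mixture cold and dark until 28 has formed should suppress Hunsdiecker decarboxylation of the hypoiodite.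

Step 19
Reactants: 30 bis-silyl ether of the target
Product: 31 (3aS,5R,6S,7S,8S,8aR)-5,7-dihydroxy-7-[(3R)-3-hydroxybutanoyl]-6-methyl-3-methylidene-2-oxooctahydro-2H-cyclohepta[b]furan-8-yl (2S)-2-methylbutanoate (CNP0291806.4)
Conditions: HF·pyridine (excess), THF, 0 → 23 °C
Reagents that add atoms: none
Why: Weakly acidic fluoride cleavage of the two secondary silyl ethers should leave the α-methylene lactone, the ester, the tertiary ketol and the β-hydroxy ketone intact.

**Compound list**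

1 | 2-bromoprop-2-en-1-ol | OCC(Br)=C | starting material
2 | [(2-bromoprop-2-en-1-yl)oxy](tert-butyl)dimethylsilane | C=C(Br)CO[Si](C)(C)C(C)(C)C | intermediate
3 | (2R)-but-3-yn-2-ol | C#C[C@@H](C)O | starting material
4 | (2R)-5-(TBSO-methyl)hex-5-en-3-yn-2-ol | C[C@@H](O)C#CC(=C)CO[Si](C)(C)C(C)(C)C | intermediate
5 | (2R,3E)-5-(TBSO-methyl)hexa-3,5-dien-2-ol | C[C@@H](O)/C=C/C(=C)CO[Si](C)(C)C(C)(C)C | intermediate
6 | ethyl (3R,4E)-3-(3-TBSO-prop-1-en-2-yl)hex-4-enoate | CCOC(=O)C[C@H](/C=C/C)C(=C)CO[Si](C)(C)C(C)(C)C | intermediate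
7 | (3R,4E)-3-(3-TBSO-prop-1-en-2-yl)hex-4-enal | O=CC[C@H](/C=C/C)C(=C)CO[Si](C)(C)C(C)(C)C | intermediate
8 | (4S)-4-benzyl-3-propanoyl-1,3-oxazolidin-2-one | CCC(=O)N1[C@@H](Cc2ccccc2)COC1=O | starting material
9 | dibutylboron Z-enolate of 8 | C/C=C(\OB(CCCC)CCCC)N1[C@@H](Cc2ccccc2)COC1=O | intermediate
10 | (4S)-4-benzyl-3-[(2S,3R,5R,6E)-5-(3-TBSO-prop-1-en-2-yl)-3-hydroxy-2-methyloct-6-enoyl]-1,3-oxazolidin-2-one | O=C1OC[C@H](Cc2ccccc2)N1C(=O)[C@@H](C)[C@H](O)C[C@H](/C=C/C)C(=C)CO[Si](C)(C)C(C)(C)C | intermediate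
11 | (2S,3R,5R,6E)-5-(3-TBSO-prop-1-en-2-yl)-3-hydroxy-N-methoxy-N,2-dimethyloct-6-enamide | CON(C)C(=O)[C@@H](C)[C@H](O)C[C@H](/C=C/C)C(=C)CO[Si](C)(C)C(C)(C)C | intermediate
12 | (2S,3R,5R,6E)-3-TBSO-5-(3-TBSO-prop-1-en-2-yl)-N-methoxy-N,2-dimethyloct-6-enamide | CON(C)C(=O)[C@@H](C)[C@H](O[Si](C)(C)C(C)(C)C)C[C@H](/C=C/C)C(=C)CO[Si](C)(C)C(C)(C)C | intermediate
13 | (4S,5R,7R,8E)-5-TBSO-7-(3-TBSO-prop-1-en-2-yl)-4-methyldeca-1,8-dien-3-one | C=CC(=O)[C@@H](C)[C@H](O[Si](C)(C)C(C)(C)C)C[C@H](/C=C/C)C(=C)CO[Si](C)(C)C(C)(C)C | intermediate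
14 | (4R,6R,7S)-6-TBSO-4-(3-TBSO-prop-1-en-2-yl)-7-methylcyclohept-2-en-1-one | O=C1C=C[C@H](C(=C)CO[Si](C)(C)C(C)(C)C)C[C@@H](O[Si](C)(C)C(C)(C)C)[C@@H]1C | intermediate
15 | 1,3-dithiane | C1CSCSC1 | starting material
16 | (2R)-2-methyloxirane | C[C@@H]1CO1 | starting material
17 | 2-lithio-1,3-dithiane | [Li]C1SCCCS1 | intermediate
18 | (2R)-1-(1,3-dithian-2-yl)propan-2-ol | C[C@@H](O)CC1SCCCS1 | intermediate
19 | tert-butyl{[(2R)-1-(1,3-dithian-2-yl)propan-2-yl]oxy}dimethylsilane | C[C@H](CC1SCCCS1)O[Si](C)(C)C(C)(C)C | intermediate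
20 | 2-lithio derivative of 19 | C[C@H](CC1([Li])SCCCS1)O[Si](C)(C)C(C)(C)C | intermediate
21 | (1R,4R,6R,7S)-6-TBSO-4-(3-TBSO-prop-1-en-2-yl)-1-{2-[(2R)-2-TBSO-propyl]-1,3-dithian-2-yl}-7-methylcyclohept-2-en-1-ol | O[C@]1(C2(C[C@@H](C)O[Si](C)(C)C(C)(C)C)SCCCS2)C=C[C@H](C(=C)CO[Si](C)(C)C(C)(C)C)C[C@@H](O[Si](C)(C)C(C)(C)C)[C@@H]1C | intermediate
22 | (3R)-3-TBSO-1-[(1R,4R,6R,7S)-6-TBSO-4-(3-TBSO-prop-1-en-2-yl)-1-hydroxy-7-methylcyclohept-2-en-1-yl]butan-1-one | O[C@]1(C(=O)C[C@@H](C)O[Si](C)(C)C(C)(C)C)C=C[C@H](C(=C)CO[Si](C)(C)C(C)(C)C)C[C@@H](O[Si](C)(C)C(C)(C)C)[C@@H]1C | intermediate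
23 | (3R)-3-TBSO-1-[(1R,4R,6R,7S)-6-TBSO-1-hydroxy-4-(3-hydroxyprop-1-en-2-yl)-7-methylcyclohept-2-en-1-yl]butan-1-one | O[C@]1(C(=O)C[C@@H](C)O[Si](C)(C)C(C)(C)C)C=C[C@H](C(=C)CO)C[C@@H](O[Si](C)(C)C(C)(C)C)[C@@H]1C | intermediate
24 | 2-[(1R,4R,5S,6R)-6-TBSO-4-hydroxy-5-methyl-4-[(3R)-3-TBSO-butanoyl]cyclohept-2-en-1-yl]prop-2-enal | O[C@]1(C(=O)C[C@@H](C)O[Si](C)(C)C(C)(C)C)C=C[C@H](C(=C)C=O)C[C@@H](O[Si](C)(C)C(C)(C)C)[C@@H]1C | intermediate
25 | 2-[(1R,4R,5S,6R)-6-TBSO-4-hydroxy-5-methyl-4-[(3R)-3-TBSO-butanoyl]cyclohept-2-en-1-yl]prop-2-enoic acid | O[C@]1(C(=O)C[C@@H](C)O[Si](C)(C)C(C)(C)C)C=C[C@H](C(=C)C(=O)O)C[C@@H](O[Si](C)(C)C(C)(C)C)[C@@H]1C | intermediate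
26 | (2S)-2-methylbutanoic acid | CC[C@H](C)C(=O)O | starting material
27 | silver (2S)-2-methylbutanoate | CC[C@H](C)C(=O)[O-].[Ag+] | intermediate
28 | (3aS,5R,6S,7R,8S,8aR)-5-TBSO-7-hydroxy-8-iodo-6-methyl-3-methylidene-7-[(3R)-3-TBSO-butanoyl]octahydro-2H-cyclohepta[b]furan-2-one | C=C1C(=O)O[C@@H]2[C@H]1C[C@@H](O[Si](C)(C)C(C)(C)C)[C@H](C)[C@@](O)(C(=O)C[C@@H](C)O[Si](C)(C)C(C)(C)C)[C@H]2I | intermediate
29 | C7–C8 epoxide of the lactone (oxirane oxygen cis to O1, trans to the butanoyl group; TBS ethers at C5 and on the side chain) | C=C1C(=O)O[C@@H]2[C@H]1C[C@@H](O[Si](C)(C)C(C)(C)C)[C@H](C)[C@]3(C(=O)C[C@@H](C)O[Si](C)(C)C(C)(C)C)O[C@H]23 | intermediate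
30 | (3aS,5R,6S,7S,8S,8aR)-5-TBSO-7-hydroxy-6-methyl-3-methylidene-2-oxo-7-[(3R)-3-TBSO-butanoyl]octahydro-2H-cyclohepta[b]furan-8-yl (2S)-2-methylbutanoate | C=C1C(=O)O[C@@H]2[C@H]1C[C@@H](O[Si](C)(C)C(C)(C)C)[C@H](C)[C@@](O)(C(=O)C[C@@H](C)O[Si](C)(C)C(C)(C)C)[C@H]2OC(=O)[C@@H](C)CC | intermediate
31 | (3aS,5R,6S,7S,8S,8aR)-5,7-dihydroxy-7-[(3R)-3-hydroxybutanoyl]-6-methyl-3-methylidene-2-oxooctahydro-2H-cyclohepta[b]furan-8-yl (2S)-2-methylbutanoate | C=C1C(=O)O[C@@H]2[C@H]1C[C@@H](O)[C@H](C)[C@@](O)(C(=O)C[C@@H](C)O)[C@H]2OC(=O)[C@@H](C)CC | target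

**Step count and risks**

Total step count: 19. Longest linear sequence: 16 steps (steps 1–10, 13–16, 18, 19).

Steps most likely to fail:

1. Step 18 (Proposed new method). The cascade may stall after iodolactonization if silver-assisted loss of iodide is slow. The hypoiodite may also be lost by decarboxylation, or the transient oxirane may undergo a 1,2-acyl shift before the acid opens it. The fallback separates the three events into known reactions, setting out from 25 and coming back at 30. Classical iodolactonization (I2, NaHCO3, MeCN, 0 °C) should give iodolactone 28, which is isolated. Ag2O in dry CH2Cl2 should close the trans-iodohydrin to epoxide 29, also isolated. Epoxide 29 is then opened at C8 with cesium (2S)-2-methylbutanoate F1 (from 26 and Cs2CO3), with 26 as proton source, in DMF at 60 °C to give 30.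

2. Step 13. The hindered, basic dithiane anion may enolize the ketone (with loss of the β-silyloxy group) instead of adding, or may add with poor facial selectivity. The fallback uses a much smaller acyl-anion surrogate, sets out from 14 and comes back at 22. Alcohol 3 is silylated (TBSCl, imidazole) to tert-butyl{[(2R)-but-3-yn-2-yl]oxy}dimethylsilane F2. Its lithium acetylide (n-BuLi, then anhydrous CeCl3) is added to 14 at −78 °C to give the propargylic alcohol F3. Silver-catalysed carboxylative cyclization (AgOAc, DBU, CO2 at 1 atm) should give the Z-alkylidene cyclic carbonate F4, with oxygen on the alkyne carbon next to the carbinol. Brief hydrolysis (LiOH, THF/H2O, 0 °C) releases CO2 and the ketone 22.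

3. Step 15. The silyl ether on the side chain (β to the ketone) may be cleaved along with the primary one, and the diol would then over-oxidize in step 16. The fallback drops the selective deprotection, sets out from 22 and comes back at 24. Complete desilylation (aq. HF, MeCN) gives the tetraol 1-[(1R,4R,6R,7S)-1,6-dihydroxy-4-(3-hydroxyprop-1-en-2-yl)-7-methylcyclohept-2-en-1-yl]-(3R)-3-hydroxybutan-1-one F5. MnO2 in CH2Cl2 oxidizes only the primary allylic alcohol, to the enal F6. TBSCl/imidazole re-silylates the two secondary hydroxyls (the tertiary one does not react) to give 24, which then goes through the chlorite stage of step 16.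

**Further compounds**

F1 | step 18 | cesium (2S)-2-methylbutanoate | CC[C@H](C)C(=O)[O-].[Cs+]
F2 | step 13 | tert-butyl{[(2R)-but-3-yn-2-yl]oxy}dimethylsilane | C#C[C@@H](C)O[Si](C)(C)C(C)(C)C
F3 | step 13 | (1R,4R,6R,7S)-6-TBSO-4-(3-TBSO-prop-1-en-2-yl)-1-[(3R)-3-TBSO-but-1-yn-1-yl]-7-methylcyclohept-2-en-1-ol | O[C@]1(C#C[C@@H](C)O[Si](C)(C)C(C)(C)C)C=C[C@H](C(=C)CO[Si](C)(C)C(C)(C)C)C[C@@H](O[Si](C)(C)C(C)(C)C)[C@@H]1C
F4 | step 13 | spiro Z-alkylidene cyclic carbonate of F3 (1,3-dioxolan-2-one spiro-fused at the carbinol carbon, exocyclic Z alkene carrying the (R)-1-TBSO-ethyl group) | O=C1O/C(=C\[C@@H](C)O[Si](C)(C)C(C)(C)C)[C@@]2(O1)C=C[C@H](C(=C)CO[Si](C)(C)C(C)(C)C)C[C@@H](O[Si](C)(C)C(C)(C)C)[C@@H]2C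
F5 | step 15 | 1-[(1R,4R,6R,7S)-1,6-dihydroxy-4-(3-hydroxyprop-1-en-2-yl)-7-methylcyclohept-2-en-1-yl]-(3R)-3-hydroxybutan-1-one | O[C@]1(C(=O)C[C@@H](C)O)C=C[C@H](C(=C)CO)C[C@@H](O)[C@@H]1C
F6 | step 15 | 2-[(1R,4R,5S,6R)-4,6-dihydroxy-4-[(3R)-3-hydroxybutanoyl]-5-methylcyclohept-2-en-1-yl]prop-2-enal | O[C@]1(C(=O)C[C@@H](C)O)C=C[C@H](C(=C)C=O)C[C@@H](O)[C@@H]1C
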